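The achiral target is disconnected through its central ring B. Its six carbons carry in sequence OH (C1), 4-hydroxybenzyl (C2), the 2-arylethyl chain (C3), a second 4-hydroxybenzyl (C4) and two CH (C5, C6), with the C1 oxygen para to C4. This is the imprint of a 4-substituted 1-methoxy-3-silyloxy-1,3-diene adding to an aryl alkynyl ketone. One Diels–Alder cycloaddition–methanol elimination forms C2–C3 and C4–C5, closes and aromatises ring B, and unites all four rings. The precursors are acyclic: diene 9 (C5, C6, C1, C2, one benzyl) and ynone 19 (C3, C4, chain, aroyl). The new para-OH then enables cation-free ketone deoxygenation.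

Key step: step 11

Assumption: the target SMILES contains no stereocentre and no stereogenic double bond. The compound is therefore achiral, and the request for a single enantiomer is met by the compound itself. Ring A denotes the 3-hydroxy-5-methoxyphenyl ring.

Step 1
Reactants: 1 3-(4-hydroxyphenyl)propanoic acid
Product: 2 3-[4-(benzyloxy)phenyl]propanoic acid
Conditions: BnBr (1.2 equiv), NaOH (3 equiv), EtOH/H2O, reflux; then aq HCl
Reagents that add atoms: benzyl bromide BrCc1ccccc1
Why: Williamson ether synthesis on the phenoxide–carboxylate dianion, in which the phenoxide is the better nucleophile and any benzyl ester formed is saponified in the same pot, so the free acid should result in one operation.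

Step 2
Reactants: 2 3-[4-(benzyloxy)phenyl]propanoic acid
Product: 4 N-methoxy-N-methyl-3-[4-(benzyloxy)phenyl]propanamide, via 1-{3-[4-(benzyloxy)phenyl]propanoyl}-1H-imidazole 3 (not isolated)
Conditions: CDI, CH2Cl2, rt; then MeNHOMe·HCl, rt
Reagents that add atoms: N,O-dimethylhydroxylamine hydrochloride CNOC.Cl; 1,1'-carbonyldiimidazole O=C(n1ccnc1)n1ccnc1 (supplies only the imidazolyl group of 3)
Why: Standard amide coupling through acyl imidazole 3, with the liberated imidazole acting as base for the amine hydrochloride.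

Step 3
Reactants: 4 N-methoxy-N-methyl-3-[4-(benzyloxy)phenyl]propanamide; 5 ethynylmagnesium bromide
Product: 7 5-[4-(benzyloxy)phenyl]pent-1-yn-3-one, via bromomagnesium salt of the tetrahedral N-methoxy-N-methyl hemiaminal adduct 6 (not isolated)
Conditions: 5 (2.5 equiv), THF, 0 °C to rt; inverse quench into cold 1 M HCl
Reagents that add atoms: none
Why: Acylation of an alkynyl Grignard reagent by an N-methoxy-N-methylamide stops at the magnesium-chelated adduct 6, which collapses to the ynone only on quenching, and inverse addition into cold acid protonates the released N,O-dimethylhydroxylamine before it can add to the terminal ynone.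

Step 4
Reactants: 7 5-[4-(benzyloxy)phenyl]pent-1-yn-3-one
Product: 8 (E)-5-[4-(benzyloxy)phenyl]-1-methoxypent-1-en-3-one
Conditions: MeOH (5 equiv), DABCO (10 mol %), CH2Cl2, 0 °C to rt
Reagents that add atoms: methanol CO
Why: Amine-catalysed oxa-Michael addition of methanol to a terminal ynone, which settles on the more stable E β-methoxy enone.

Step 5
Reactants: 8 (E)-5-[4-(benzyloxy)phenyl]-1-methoxypent-1-en-3-one
Product: 9 (1E,3Z)-5-[4-(benzyloxy)phenyl]-3-(tert-butyldimethylsilyloxy)-1-methoxypenta-1,3-diene
Conditions: TBSOTf (1.2 equiv), Et3N (2 equiv), Et2O, 0 °C; filtration through Et3N-deactivated alumina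
Reagents that add atoms: tert-butyldimethylsilyl triflate CC(C)(C)[Si](C)(C)OS(=O)(=O)C(F)(F)F
Why: Soft enolisation with silyl triflate and amine can only go toward the single enolisable CH2 and should give the 3Z silyl dienol ether (benzyl group away from the vinyl residue), while the TBS group lets this non-distillable diene be freed of amine salts and withstand the long heating and the methanol released in step 11.

Step 6
Reactants: 10 methyl 3-hydroxy-5-methoxybenzoate
Product: 11 methyl 3-(benzyloxy)-5-methoxybenzoate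
Conditions: BnBr, K2CO3, acetone, reflux
Reagents that add atoms: benzyl bromide BrCc1ccccc1
Why: Williamson etherification of the only acidic OH under conditions that leave the methyl ester intact.

Step 7
Reactants: 11 methyl 3-(benzyloxy)-5-methoxybenzoate
Product: 12 [3-(benzyloxy)-5-methoxyphenyl]methanol
Conditions: LiAlH4, THF, 0 °C; aq NaOH work-up
Reagents that add atoms: none
Why: Hydride reduction of the ester to the primary benzylic alcohol, to which both aryl ethers are inert.

Step 8
Reactants: 12 [3-(benzyloxy)-5-methoxyphenyl]methanol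
Product: 13 3-(benzyloxy)-5-methoxybenzyl bromide
Conditions: PBr3 (0.4 equiv), CH2Cl2, 0 °C
Reagents that add atoms: phosphorus tribromide BrP(Br)Br
Why: Bromination through the phosphite ester with SN2 displacement, and because both alkoxy groups are meta to the benzylic carbon the bromide should be stable enough to handle.

Step 9
Reactants: 14 1-(trimethylsilyl)propyne; 13 3-(benzyloxy)-5-methoxybenzyl bromide
Product: 17 1-(benzyloxy)-3-(but-3-yn-1-yl)-5-methoxybenzene, via 3-(trimethylsilyl)prop-2-yn-1-yllithium 15 (not isolated), via {4-[3-(benzyloxy)-5-methoxyphenyl]but-1-yn-1-yl}trimethylsilane 16 (not isolated)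
Conditions: 14 (1.3 equiv), n-BuLi (1.25 equiv), THF, −78 °C; 13, −78 °C to rt; then MeOH, K2CO3 (cat.), rt
Reagents that add atoms: n-butyllithium [Li]CCCC (supplies only the lithium of 15)
Why: Propargylic lithiation of the silyl-capped alkyne and SN2 alkylation by the benzylic bromide (the silyl group blocks the alkyne terminus and disfavours allene formation), followed in the same pot by base-catalysed methanolysis of the C(sp)–Si bond.

Step 10
Reactants: 17 1-(benzyloxy)-3-(but-3-yn-1-yl)-5-methoxybenzene; 18 4-(benzyloxy)benzoyl chloride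
Product: 19 1-[4-(benzyloxy)phenyl]-5-[3-(benzyloxy)-5-methoxyphenyl]pent-2-yn-1-one
Conditions: PdCl2(PPh3)2 (2 mol %), CuI (4 mol %), Et3N (1.5 equiv), THF, rt; chromatography to remove Pd and phosphine
Reagents that add atoms: none
Why: Acyl Sonogashira coupling of a terminal alkyne with an aroyl chloride runs at room temperature, where the propargylic CH2 should not isomerise, and removing phosphine and palladium guards against ynone-to-dienone isomerisation in the next, hot step.

Step 11
Reactants: 9 (1E,3Z)-5-[4-(benzyloxy)phenyl]-3-(tert-butyldimethylsilyloxy)-1-methoxypenta-1,3-diene; 19 1-[4-(benzyloxy)phenyl]-5-[3-(benzyloxy)-5-methoxyphenyl]pent-2-yn-1-one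
Product: 22 [4-(benzyloxy)phenyl]{3-[4-(benzyloxy)benzyl]-2-{2-[3-(benzyloxy)-5-methoxyphenyl]ethyl}-4-hydroxyphenyl}methanone, via rac-[4-(benzyloxy)phenyl]{cis-3-[4-(benzyloxy)benzyl]-2-{2-[3-(benzyloxy)-5-methoxyphenyl]ethyl}-4-(tert-butyldimethylsilyloxy)-6-methoxycyclohexa-1,4-dien-1-yl}methanone 20 (not isolated), via the O-TBS ether of 22 21 (not isolated)
Conditions: 9 (1.5 equiv), BHT (cat.), o-xylene (concentrated), 140 °C, sealed, Ar; then TBAF/AcOH (1:1), THF, 0 °C to rt
Reagents that add atoms: none
Why: This is a normal-electron-demand, concerted but asynchronous [4+2] cycloaddition in which the HOMO of 9, raised by the 1-OMe and 3-OSi donors, has its largest coefficient at the benzyl-bearing terminus C4, which bonds first to the β-carbon of ynone 19 (largest LUMO coefficient) while the methoxy-bearing C1 closes onto the α-carbon. It is the known Diels–Alder/elimination benzannulation of 1-alkoxy-3-silyloxy-1,3-dienes with acetylenic ketones to para-acylphenols. Ring B is the only ring closed, by intermolecular cycloaddition that forms its C2–C3 and C4–C5 bonds, and the 1,4-cyclohexadiene 20 aromatises without an oxidant because its allylic, silyloxy-activated methoxy group ionises and the ring C–H beside the benzyl group is lost (net 1,4-elimination of methanol) to give 21. The two sp3 ring carbons of 20 are set cis by suprafacial addition to the 1E,3Z diene (both substituents outside) but are erased on aromatisation, so no stereocontrol is needed. The step needs regioselectivity (aroyl para to the new oxygen, chain between the two benzylic carbons), secured by the matched polarisation of two donors against one acceptor, and chemoselectivity for C≡C over C=O, secured by heating without any Lewis acid. The TBS ether resists the methanol released, and buffered fluoride then converts 21, and any unaromatised 20 by β-elimination of methoxide, into phenol 22.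

Step 12
Reactants: 22 [4-(benzyloxy)phenyl]{3-[4-(benzyloxy)benzyl]-2-{2-[3-(benzyloxy)-5-methoxyphenyl]ethyl}-4-hydroxyphenyl}methanone
Product: 25 2,4-bis[4-(benzyloxy)benzyl]-3-{2-[3-(benzyloxy)-5-methoxyphenyl]ethyl}phenol, via rac-2-[4-(benzyloxy)benzyl]-4-{[4-(benzyloxy)phenyl](hydroxy)methyl}-3-{2-[3-(benzyloxy)-5-methoxyphenyl]ethyl}phenol 23 (not isolated), via 2-[4-(benzyloxy)benzyl]-4-[4-(benzyloxy)benzylidene]-3-{2-[3-(benzyloxy)-5-methoxyphenyl]ethyl}cyclohexa-2,5-dien-1-one 24 (not isolated)
Conditions: NaBH4 (excess, in portions), aq NaOH, i-PrOH/THF, reflux; then aq HCl to pH 5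
Reagents that add atoms: none
Why: In this known alkaline borohydride deoxygenation of para-hydroxyaryl ketones, hydride gives benzhydrol 23, whose para-phenoxide expels hydroxide (1,6-elimination) to para-quinone methide 24, which takes a second hydride at the exocyclic carbon, so no free diarylmethyl cation arises that the electron-rich ring A could trap in a seven-membered Friedel–Crafts closure, and the benzyl ethers are untouched.

Step 13
Reactants: 25 2,4-bis[4-(benzyloxy)benzyl]-3-{2-[3-(benzyloxy)-5-methoxyphenyl]ethyl}phenol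
Product: 26 2,4-bis(4-hydroxybenzyl)-3-[2-(3-hydroxy-5-methoxyphenyl)ethyl]phenol (target CNP0518900.0)
Conditions: H2 (1 atm), 10% Pd/C, EtOAc/EtOH, rt
Reagents that add atoms: none
Why: Catalytic hydrogenolysis cleaves the three aryl benzyl ethers under neutral conditions that leave the methyl ether, the diarylmethane C–C bonds and the arenes intact.

Compound list
1 | 3-(4-hydroxyphenyl)propanoic acid | OC(=O)CCc1ccc(O)cc1 | starting material
2 | 3-[4-(benzyloxy)phenyl]propanoic acid | OC(=O)CCc1ccc(OCc2ccccc2)cc1 | intermediate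
3 | 1-{3-[4-(benzyloxy)phenyl]propanoyl}-1H-imidazole | O=C(CCc1ccc(OCc2ccccc2)cc1)n1ccnc1 | intermediate
4 | N-methoxy-N-methyl-3-[4-(benzyloxy)phenyl]propanamide | CON(C)C(=O)CCc1ccc(OCc2ccccc2)cc1 | intermediate
5 | ethynylmagnesium bromide | C#C[Mg]Br | starting material
6 | bromomagnesium salt of the tetrahedral N-methoxy-N-methyl hemiaminal adduct (racemic) | C#CC(O[Mg]Br)(CCc1ccc(OCc2ccccc2)cc1)N(C)OC | intermediate
7 | 5-[4-(benzyloxy)phenyl]pent-1-yn-3-one | C#CC(=O)CCc1ccc(OCc2ccccc2)cc1 | intermediate
8 | (E)-5-[4-(benzyloxy)phenyl]-1-methoxypent-1-en-3-one | CO/C=C/C(=O)CCc1ccc(OCc2ccccc2)cc1 | intermediate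
9 | (1E,3Z)-5-[4-(benzyloxy)phenyl]-3-(tert-butyldimethylsilyloxy)-1-methoxypenta-1,3-diene | CO/C=C/C(O[Si](C)(C)C(C)(C)C)=C/Cc1ccc(OCc2ccccc2)cc1 | intermediate
10 | methyl 3-hydroxy-5-methoxybenzoate | COC(=O)c1cc(O)cc(OC)c1 | starting material
11 | methyl 3-(benzyloxy)-5-methoxybenzoate | COC(=O)c1cc(OC)cc(OCc2ccccc2)c1 | intermediate
12 | [3-(benzyloxy)-5-methoxyphenyl]methanol | COc1cc(CO)cc(OCc2ccccc2)c1 | intermediate
13 | 3-(benzyloxy)-5-methoxybenzyl bromide | COc1cc(CBr)cc(OCc2ccccc2)c1 | intermediate
14 | 1-(trimethylsilyl)propyne | CC#C[Si](C)(C)C | starting material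
15 | 3-(trimethylsilyl)prop-2-yn-1-yllithium | [Li]CC#C[Si](C)(C)C | intermediate
16 | {4-[3-(benzyloxy)-5-methoxyphenyl]but-1-yn-1-yl}trimethylsilane | COc1cc(CCC#C[Si](C)(C)C)cc(OCc2ccccc2)c1 | intermediate
17 | 1-(benzyloxy)-3-(but-3-yn-1-yl)-5-methoxybenzene | C#CCCc1cc(OC)cc(OCc2ccccc2)c1 | intermediate
18 | 4-(benzyloxy)benzoyl chloride | O=C(Cl)c1ccc(OCc2ccccc2)cc1 | starting material
19 | 1-[4-(benzyloxy)phenyl]-5-[3-(benzyloxy)-5-methoxyphenyl]pent-2-yn-1-one | O=C(C#CCCc1cc(OC)cc(OCc2ccccc2)c1)c1ccc(OCc2ccccc2)cc1 | intermediate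
20 | cis-3,6-disubstituted cyclohexa-1,4-diene cycloadduct (racemic, one enantiomer drawn) | CO[C@@H]1C=C(O[Si](C)(C)C(C)(C)C)[C@H](Cc2ccc(OCc3ccccc3)cc2)C(CCc2cc(OC)cc(OCc3ccccc3)c2)=C1C(=O)c1ccc(OCc2ccccc2)cc1 | intermediate
21 | [4-(benzyloxy)phenyl]{3-[4-(benzyloxy)benzyl]-2-{2-[3-(benzyloxy)-5-methoxyphenyl]ethyl}-4-(tert-butyldimethylsilyloxy)phenyl}methanone | COc1cc(OCc2ccccc2)cc(CCc2c(C(=O)c3ccc(OCc4ccccc4)cc3)ccc(O[Si](C)(C)C(C)(C)C)c2Cc2ccc(OCc3ccccc3)cc2)c1 | intermediate
22 | [4-(benzyloxy)phenyl]{3-[4-(benzyloxy)benzyl]-2-{2-[3-(benzyloxy)-5-methoxyphenyl]ethyl}-4-hydroxyphenyl}methanone | COc1cc(OCc2ccccc2)cc(CCc2c(C(=O)c3ccc(OCc4ccccc4)cc3)ccc(O)c2Cc2ccc(OCc3ccccc3)cc2)c1 | intermediate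
23 | 2-[4-(benzyloxy)benzyl]-4-{[4-(benzyloxy)phenyl](hydroxy)methyl}-3-{2-[3-(benzyloxy)-5-methoxyphenyl]ethyl}phenol (racemic) | COc1cc(OCc2ccccc2)cc(CCc2c(C(O)c3ccc(OCc4ccccc4)cc3)ccc(O)c2Cc2ccc(OCc3ccccc3)cc2)c1 | intermediate
24 | para-quinone methide, 2-[4-(benzyloxy)benzyl]-4-[4-(benzyloxy)benzylidene]-3-{2-[3-(benzyloxy)-5-methoxyphenyl]ethyl}cyclohexa-2,5-dien-1-one (exocyclic geometry undefined and of no consequence) | O=C1C=CC(=Cc2ccc(OCc3ccccc3)cc2)C(CCc2cc(OC)cc(OCc3ccccc3)c2)=C1Cc1ccc(OCc2ccccc2)cc1 | intermediate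
25 | 2,4-bis[4-(benzyloxy)benzyl]-3-{2-[3-(benzyloxy)-5-methoxyphenyl]ethyl}phenol | COc1cc(OCc2ccccc2)cc(CCc2c(Cc3ccc(OCc4ccccc4)cc3)ccc(O)c2Cc2ccc(OCc3ccccc3)cc2)c1 | intermediate
26 | 2,4-bis(4-hydroxybenzyl)-3-[2-(3-hydroxy-5-methoxyphenyl)ethyl]phenol (achiral) | COc1cc(O)cc(CCc2c(Cc3ccc(O)cc3)ccc(O)c2Cc2ccc(O)cc2)c1 | target

Total step count: 13.
Longest linear sequence: 8 steps (steps 6–10, then 11–13). The diene arm (steps 1–5, then 11–13) is equally long.

Steps most likely to fail

Step 11. The cycloaddition joins two substituted termini. It may be so slow that thermal degradation of the diene, or prototropic isomerisation of the ynone to a conjugated dienone, overtakes it. The fallback sets out from 7 and returns at 21, replacing the diene by a far more reactive 1-amino-3-silyloxy diene.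
- Dimethylamine (THF, 0 °C) should add to 7 to give (E)-5-[4-(benzyloxy)phenyl]-1-(dimethylamino)pent-1-en-3-one F1.
- KHMDS then TBSCl (THF, −78 °C) should convert it into (1E,3Z)-5-[4-(benzyloxy)phenyl]-3-(tert-butyldimethylsilyloxy)-N,N-dimethylpenta-1,3-dien-1-amine F2.
- This diene should add to 19 at 60–80 °C in toluene with the same regiochemistry, giving the cis-6-(dimethylamino)cyclohexa-1,4-diene cycloadduct F3.
- Mild acid (AcOH) should expel the amine to give 21, and the fluoride treatment of step 11 then leads to 22.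

Step 12. Three things may go wrong:
- hydride delivery to the phenoxide-deactivated, ortho-substituted ketone may stall;
- the 1,6-elimination may stall in the poorly solubilising alkaline medium;
- the quinone methide may oligomerise faster than it is reduced.

The fallback sets out from 22 and returns at 26, replacing the anionic deoxygenation by surface hydrogenolysis. LiAlH4 (THF, 0 °C) should give benzhydrol 23, which would be used crude without contact with silica gel. H2 over Pd(OH)2/C in neutral EtOAc/EtOH should then cleave the doubly benzylic C–OH bond together with the three benzyl ethers. The endgame stays at two steps, and this fallback makes no compound outside the list (F0).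

Step 3. The released N,O-dimethylhydroxylamine may add in conjugate fashion to the terminal ynone during the quench, or the ynone may oligomerise under base. Either would erode the material. The fallback sets out from 4 and returns at 7 by an addition–oxidation sequence that never exposes the ynone to an amine.
- DIBAL-H (THF, −78 °C) should give 3-[4-(benzyloxy)phenyl]propanal F4.
- Reagent 5 (THF, 0 °C) should add to it to give racemic 5-[4-(benzyloxy)phenyl]pent-1-yn-3-ol F5.
- MnO2 (CH2Cl2, rt) or Dess–Martin periodinane should oxidise F5 to 7.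

Further compounds
F1 | step 11 | (E)-5-[4-(benzyloxy)phenyl]-1-(dimethylamino)pent-1-en-3-one | CN(C)/C=C/C(=O)CCc1ccc(OCc2ccccc2)cc1
F2 | step 11 | (1E,3Z)-5-[4-(benzyloxy)phenyl]-3-(tert-butyldimethylsilyloxy)-N,N-dimethylpenta-1,3-dien-1-amine | CN(C)/C=C/C(O[Si](C)(C)C(C)(C)C)=C/Cc1ccc(OCc2ccccc2)cc1
F3 | step 11 | cis-6-(dimethylamino)cyclohexa-1,4-diene cycloadduct (racemic, one enantiomer drawn) | CN(C)[C@@H]1C=C(O[Si](C)(C)C(C)(C)C)[C@H](Cc2ccc(OCc3ccccc3)cc2)C(CCc2cc(OC)cc(OCc3ccccc3)c2)=C1C(=O)c1ccc(OCc2ccccc2)cc1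
F0 | step 12 | none | none
F4 | step 3 | 3-[4-(benzyloxy)phenyl]propanal | O=CCCc1ccc(OCc2ccccc2)cc1
F5 | step 3 | 5-[4-(benzyloxy)phenyl]pent-1-yn-3-ol (racemic) | C#CC(O)CCc1ccc(OCc2ccccc2)cc1
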